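**Retrosynthetic overview**
1. No ring is built. The coumarin bicycle is bought as umbelliferone (1) and only functionalised at C8: Duff formylation (aldimine 2, then phenol aldehyde 3) and O-methylation give aldehyde 4.
2. The C5 side chain arrives with its ester already in place: methacrolein (5) and isovaleric anhydride (6) give the gem-diester (acylal) 7.
3. Key disconnection of target 8: the C1'–C2' bond between the two oxygen-bearing carbons, i.e. between the formyl carbon of 4 and the former formyl carbon of 5, both natural electrophiles.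
4. Forward, iridium turns 7 into a nucleophilic 1-acyloxy-2-methylallyl unit (polarity reversal at the methacrolein carbonyl carbon). Its reductive, enantioselective addition to 4 forms the C–C bond, both stereocentres (1'R,2'S = anti/erythro) and the regiodefined 2'-monoester in one step.

Assumption: the (S)-SEGPHOS iridium catalyst in step 4 is taken to add to the Si face of the aldehyde, by analogy with aryl aldehyde allylation and crotylation by this catalyst family and recalled rather than verified; if the first run gives the antipode (Mosher analysis), the (R)-ligand is used with no other change.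

**Route**

Step 1
Reactants: 1 umbelliferone (7-hydroxy-2H-chromen-2-one)
Product: 3 7-hydroxy-2-oxo-2H-chromene-8-carbaldehyde, via 8-(iminomethyl)-7-hydroxycoumarin 2 (not isolated)
Conditions: HMTA (2 equiv), TFA, reflux, 8 h; then H2O, 60 °C, 1 h
Reagents that add atoms: hexamethylenetetramine C1N2CN3CN1CN(C2)C3; water O
Why: Duff formylation: the HMTA-derived iminium aminomethylates the phenol at its most nucleophilic ortho position C8 (between the 7-OH and the ring oxygen), hydride transfer to a second iminium oxidises the benzylamine to aldimine 2, and water hydrolyses it to the H-bonded o-hydroxy aldehyde; the lactone is stable to hot TFA and no stereocentre is formed.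

Step 2
Reactants: 3 7-hydroxy-2-oxo-2H-chromene-8-carbaldehyde
Product: 4 7-methoxy-2-oxo-2H-chromene-8-carbaldehyde
Conditions: MeI (1.5 equiv), K2CO3 (2 equiv), DMF, rt, 6 h
Reagents that add atoms: iodomethane CI
Why: Williamson ether synthesis: the acidic phenol ortho to the formyl group is deprotonated by K2CO3 and methylated by MeI in an SN2 reaction, while the non-enolisable aldehyde and the lactone are inert to these anhydrous, mildly basic conditions.

Step 3
Reactants: 5 methacrolein (2-methylprop-2-enal); 6 isovaleric anhydride (3-methylbutanoic anhydride)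
Product: 7 2-methylprop-2-ene-1,1-diyl bis(3-methylbutanoate)
Conditions: 6 (1.05 equiv), FeCl3 (1 mol%), BHT (cat.), neat, 0 °C → rt, 2 h; aq. NaHCO3 wash; vacuum distillation
Reagents that add atoms: none
Why: Lewis-acid-catalysed acylal formation (1,1-diacyloxylation of an aldehyde by an anhydride, as in the preparation of allylidene diacetate from acrolein): the activated carbonyl is acylated and captured by isovalerate in an addition that loses no atoms, with low temperature and BHT suppressing polymerisation and 1,3-transposition.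

Step 4
Reactants: 4 7-methoxy-2-oxo-2H-chromene-8-carbaldehyde; 7 2-methylprop-2-ene-1,1-diyl bis(3-methylbutanoate)
Product: 8 (1R,2S)-1-hydroxy-1-(7-methoxy-2-oxo-2H-chromen-8-yl)-3-methylbut-3-en-2-yl 3-methylbutanoate
Conditions: 7 (2 equiv), preformed (S)-SEGPHOS π-allyl-iridium C,O-(4-cyano-3-nitrobenzoate) complex (5 mol%), i-PrOH (2 equiv), K3PO4 (1 equiv), THF (0.5 M), 80 °C, 36 h; pH 7 buffer work-up, neutral silica
Reagents that add atoms: none
Why: Proposed new method: this extends the known Krische-type iridium-catalysed transfer-hydrogenative anti-(α-acyloxy)allylation of aldehydes with acrolein gem-dibenzoate to a 2-methyl-substituted gem-di(alkanoate) — Ir(I) ionises one isovalerate of 7 to a 1-acyloxy-2-methyl-π-allyl-iridium(III), whose (E)-σ-allyl form (Ir on CH2, acyloxy trans to it) adds through its oxygen-bearing carbon to the Ir-bound aldehyde in a closed chair transition state (aryl equatorial, hence anti), the (S)-SEGPHOS/C,O-benzoate environment selecting the Si face of the aldehyde (1'R, and with anti addition 2'S), after which i-PrOH exchanges the alkoxide and β-hydride elimination with loss of acetone returns Ir(I); the ester stays on O2' and the new carbinol is the free 1'-OH.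

**Compound list**
1 | umbelliferone (7-hydroxy-2H-chromen-2-one) | O=c1ccc2ccc(O)cc2o1 | starting material
2 | 8-(iminomethyl)-7-hydroxycoumarin (Duff aldimine, protonated in TFA) | N=Cc1c(O)ccc2ccc(=O)oc12 | intermediate
3 | 7-hydroxy-2-oxo-2H-chromene-8-carbaldehyde | O=Cc1c(O)ccc2ccc(=O)oc12 | intermediate
4 | 7-methoxy-2-oxo-2H-chromene-8-carbaldehyde | COc1ccc2ccc(=O)oc2c1C=O | intermediate
5 | methacrolein (2-methylprop-2-enal) | C=C(C)C=O | starting material
6 | isovaleric anhydride (3-methylbutanoic anhydride) | CC(C)CC(=O)OC(=O)CC(C)C | starting material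
7 | 2-methylprop-2-ene-1,1-diyl bis(3-methylbutanoate) | C=C(C)C(OC(=O)CC(C)C)OC(=O)CC(C)C | intermediate
8 | (1R,2S)-1-hydroxy-1-(7-methoxy-2-oxo-2H-chromen-8-yl)-3-methylbut-3-en-2-yl 3-methylbutanoate | C=C(C)[C@H](OC(=O)CC(C)C)[C@H](O)c1c(OC)ccc2ccc(=O)oc12 | target

**Totals**
Total step count: 4. Longest linear sequence: 3 (steps 1, 2, 4); step 3 is a one-step side branch.

**Three steps most likely to fail**

Step 4 (highest risk). The 2-methyl group and the alkanoate leaving group both slow ionisation of 7. A(1,2) strain in the (E)-σ-allyl may lower the anti:syn ratio. The hindered di-ortho-substituted aldehyde may react slowly. Base at 80 °C may cause 2'→1' acyl migration.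
Fallback, setting out from 4 and returning at 8: a stoichiometric chiral α-alkoxyallyl borane gives the syn adduct, and the ester is then introduced with inversion at C2'. Methallyl alcohol is protected (MOMCl, i-Pr2NEt, CH2Cl2) as 3-(methoxymethoxy)-2-methylprop-1-ene F1. F1 is lithiated at the oxygen-bearing carbon (s-BuLi, THF, −78 °C) and trapped with (−)-Ipc2BOMe, then BF3·OEt2, to give B-[(Z)-3-(methoxymethoxy)-2-methylallyl]diisopinocampheylborane F2, used in situ. Addition of F2 to 4 at −78 °C with ethanolamine work-up gives 8-[(1R,2R)-1-hydroxy-2-(methoxymethoxy)-3-methylbut-3-en-1-yl]-7-methoxy-2H-chromen-2-one F3 (chair transition state, Z-reagent gives syn, the (+)-α-pinene-derived borane attacks the Si face). Silylation (TBSOTf, 2,6-lutidine, CH2Cl2, 0 °C) gives 8-[(1R,2R)-1-(tert-butyldimethylsilyloxy)-2-(methoxymethoxy)-3-methylbut-3-en-1-yl]-7-methoxy-2H-chromen-2-one F4. Selective MOM cleavage (ZnBr2, n-PrSH, CH2Cl2, 0 °C) gives 8-[(1R,2R)-1-(tert-butyldimethylsilyloxy)-2-hydroxy-3-methylbut-3-en-1-yl]-7-methoxy-2H-chromen-2-one F5. Mitsunobu esterification with isovaleric acid (PPh3, DIAD, THF, 0 °C → rt) inverts C2' and gives (1R,2S)-1-(tert-butyldimethylsilyloxy)-1-(7-methoxy-2-oxo-2H-chromen-8-yl)-3-methylbut-3-en-2-yl 3-methylbutanoate F6. HF·pyridine in THF at 0 °C (acidic, so no acyl migration) then releases 8.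

Step 3. Methacrolein may polymerise, or the acylal may transpose under acid.
Fallback, setting out from 5 and returning at 8: methacrolein and isovaleryl chloride with catalytic ZnCl2 (CH2Cl2, −20 °C → rt) give 3-chloro-2-methylprop-1-en-1-yl 3-methylbutanoate F7 as an E/Z mixture (1,2-addition, then allylic chloride shift). F7 replaces 7 in the iridium coupling with 4 under the step 4 conditions. Its primary allylic chloride ionises more readily than a carboxylate, and both geometric isomers converge on the same 1-acyloxy-2-methyl-π-allyl-iridium, so 8 is formed directly.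

Step 1. The Duff reaction on umbelliferone can give modest yields and some 6-formyl isomer.
Fallback, setting out from 1 and returning at 4: regioselective iodination (I2, KI, aq. NH3, rt) gives 7-hydroxy-8-iodo-2H-chromen-2-one F8. Methylation (MeI, K2CO3, DMF) gives 8-iodo-7-methoxy-2H-chromen-2-one F9. Palladium-catalysed reductive carbonylation (Pd(OAc)2, di(1-adamantyl)-n-butylphosphine, CO/H2 1:1 at 5 bar, TMEDA, toluene, 100 °C) converts the aryl iodide into aldehyde 4, bypassing 2 and 3.

**Further compounds**
F1 | step 4 | 3-(methoxymethoxy)-2-methylprop-1-ene | C=C(C)COCOC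
F2 | step 4 | B-[(Z)-3-(methoxymethoxy)-2-methylallyl]diisopinocampheylborane (Ipc groups from (+)-α-pinene) | COCO/C=C(/C)CB([C@@H]1C[C@@H]2C[C@H]([C@H]1C)C2(C)C)[C@@H]1C[C@@H]2C[C@H]([C@H]1C)C2(C)C
F3 | step 4 | 8-[(1R,2R)-1-hydroxy-2-(methoxymethoxy)-3-methylbut-3-en-1-yl]-7-methoxy-2H-chromen-2-one | C=C(C)[C@@H](OCOC)[C@H](O)c1c(OC)ccc2ccc(=O)oc12
F4 | step 4 | 8-[(1R,2R)-1-(tert-butyldimethylsilyloxy)-2-(methoxymethoxy)-3-methylbut-3-en-1-yl]-7-methoxy-2H-chromen-2-one | C=C(C)[C@@H](OCOC)[C@H](O[Si](C)(C)C(C)(C)C)c1c(OC)ccc2ccc(=O)oc12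
F5 | step 4 | 8-[(1R,2R)-1-(tert-butyldimethylsilyloxy)-2-hydroxy-3-methylbut-3-en-1-yl]-7-methoxy-2H-chromen-2-one | C=C(C)[C@@H](O)[C@H](O[Si](C)(C)C(C)(C)C)c1c(OC)ccc2ccc(=O)oc12
F6 | step 4 | (1R,2S)-1-(tert-butyldimethylsilyloxy)-1-(7-methoxy-2-oxo-2H-chromen-8-yl)-3-methylbut-3-en-2-yl 3-methylbutanoate | C=C(C)[C@H](OC(=O)CC(C)C)[C@H](O[Si](C)(C)C(C)(C)C)c1c(OC)ccc2ccc(=O)oc12
F7 | step 3 | 3-chloro-2-methylprop-1-en-1-yl 3-methylbutanoate (E/Z mixture) | ClCC(C)=COC(=O)CC(C)C
F8 | step 1 | 7-hydroxy-8-iodo-2H-chromen-2-one | O=c1ccc2ccc(O)c(I)c2o1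
F9 | step 1 | 8-iodo-7-methoxy-2H-chromen-2-one | COc1ccc2ccc(=O)oc2c1I
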